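A direct plan would build each benzophenone from two finished benzene rings and make the methylene bridge last.
The aryl-lithium from 1-methoxy-3,5-bis(methoxymethoxy)benzene A1 would add to 4-(benzyloxy)-2-methoxy-6-methylbenzaldehyde A2, and oxidation of the carbinol and cleavage of the acetals would give benzophenone A3.
A3 would be aminomethylated to the Mannich base A4, A4 heated with more A3 to give the bis(benzyl ether) A5 through an o-quinone methide, and hydrogenolysis would finish.
Its weakest steps would be:
(a) the addition of the aryl-lithium of A1 to aldehyde A2, together with the oxidation and acetal cleavage it forces: three operations and a redox detour for one hindered aryl–carbonyl bond;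
(b) the mono-aminomethylation of A3, which must stop at one of two equivalent ring carbons on late material;
(c) the o-quinone methide coupling, which needs a threefold excess of the advanced benzophenone A3 to hold back oligomers and is the step least welcome on precious material.

Plan of the new route (ring A = bridged phloroglucinol ring, numbered C1 aroyl, C2 OH, C3 CH2, C4 OMe, C5 H, C6 OH; ring B = 4-hydroxy-2-methoxy-6-methylphenyl).
The retrosynthesis first cuts the ring bond C1–C2 in each ring A, which unfolds both rings into 4-methoxy-2-pyranones; it then cuts the two CH2–C(=O)Ar bonds, and last the two pyranone C3–CH2 bonds.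
The feature used: ring A has oxygen on the alternate carbons C2, C4 and C6 and the ketone carbon on C1. Read from C2 round to C1 and on to the ketone carbon, these are the seven carbons of a 3,5,7-trioxoheptanoate with the bridge on its C2 and the only O-methyl on its C3; the molecule is symmetric about the CH2.
Forward, the bridge is made first from two triacetic acid lactones and formaldehyde, ring B is attached to an unhindered CH2 carbanion, and both rings A are closed last in one double Claisen condensation.
The aryl-lithium/oxidation detour, the Mannich step, the coupling of two benzophenones and any ring-A protecting group do not occur.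

Key step: step 8

Remark: 2,4-dihydroxy-6-methylbenzaldehyde, the starting material of step 3, is taken as a catalogue compound (it is the Vilsmeier formylation product of orcinol). The target is achiral, so no stereocentre has to be set.

Step 1
Reactants: 1 4-hydroxy-6-methyl-2H-pyran-2-one (triacetic acid lactone, 2 equiv); 2 formaldehyde (37% aqueous, 1 equiv)
Product: 4 3,3'-methylenebis(4-hydroxy-6-methyl-2H-pyran-2-one), via methylidenepyrandione 3 (not isolated)
Conditions: EtOH–H2O, 70 °C; product filtered off
Reagents that add atoms: none
Why: Knoevenagel condensation of formaldehyde at C3, the only nucleophilic carbon of the 4-hydroxy-2-pyranone, gives the 3-methylidene-2,4-dione 3, which is trapped at once by a second lactone in a Michael addition (the reaction type that turns 4-hydroxycoumarin into dicoumarol), so the 2:1 union is inherent and the poorly soluble bis-lactone should leave the solution before it reacts further.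

Step 2
Reactants: 4 3,3'-methylenebis(4-hydroxy-6-methyl-2H-pyran-2-one)
Product: 5 3,3'-methylenebis(4-methoxy-6-methyl-2H-pyran-2-one)
Conditions: Me2SO4 (3 equiv), K2CO3 (4 equiv), acetone, reflux
Reagents that add atoms: dimethyl sulfate COS(=O)(=O)OC
Why: O-alkylation of the two vinylogous acids with the hard electrophile dimethyl sulfate, the standard conditions that convert triacetic acid lactone into its 4-methyl ether rather than the 2-methoxy-4-pyranone; this fixes the future ring-A methoxy group and masks O4 for the carbanion chemistry that follows.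

Step 3
Reactants: 6 2,4-dihydroxy-6-methylbenzaldehyde
Product: 7 2-hydroxy-6-methyl-4-[(triisopropylsilyl)oxy]benzaldehyde
Conditions: i-Pr3SiCl (1.05 equiv), imidazole (2 equiv), CH2Cl2, 0 °C → rt
Reagents that add atoms: triisopropylsilyl chloride CC(C)[Si](Cl)(C(C)C)C(C)C
Why: Silyl ether formation at the free 4-hydroxyl, the 2-hydroxyl being held in a hydrogen bond to the aldehyde; the bulky triisopropylsilyl group is chosen because it should survive carbonate, chlorite, oxalyl chloride and lithium amide.

Step 4
Reactants: 7 2-hydroxy-6-methyl-4-[(triisopropylsilyl)oxy]benzaldehyde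
Product: 8 2-methoxy-6-methyl-4-[(triisopropylsilyl)oxy]benzaldehyde
Conditions: MeI (3 equiv), K2CO3 (2 equiv), acetone, 45 °C
Reagents that add atoms: iodomethane CI
Why: Williamson O-methylation of the remaining chelated phenol; no other alkylatable site is present and the hindered silyl ether resists K2CO3 in acetone.

Step 5
Reactants: 8 2-methoxy-6-methyl-4-[(triisopropylsilyl)oxy]benzaldehyde
Product: 9 2-methoxy-6-methyl-4-[(triisopropylsilyl)oxy]benzoic acid
Conditions: NaClO2 (3 equiv), NaH2PO4 (3 equiv), 2-methyl-2-butene (10 equiv), t-BuOH–H2O, rt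
Reagents that add atoms: sodium chlorite [Na+].[O-]Cl=O
Why: Pinnick (Lindgren) oxidation of the aromatic aldehyde at about pH 4, where the aryl silyl ether is stable; excess 2-methyl-2-butene removes the hypochlorous acid that could chlorinate the electron-rich ring.

Step 6
Reactants: 9 2-methoxy-6-methyl-4-[(triisopropylsilyl)oxy]benzoic acid
Product: 10 2-methoxy-6-methyl-4-[(triisopropylsilyl)oxy]benzoyl chloride
Conditions: (COCl)2 (1.5 equiv), DMF (cat.), CH2Cl2, 0 °C → rt; evaporated and used crude
Reagents that add atoms: oxalyl chloride O=C(Cl)C(=O)Cl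
Why: Acid chloride formation through the Vilsmeier-type chloroiminium salt; only gases are formed, and the aryl silyl and methyl ethers should tolerate the brief exposure to HCl in CH2Cl2.

Step 7
Reactants: 5 3,3'-methylenebis(4-methoxy-6-methyl-2H-pyran-2-one); 10 2-methoxy-6-methyl-4-[(triisopropylsilyl)oxy]benzoyl chloride (2.3 equiv)
Product: 13 3,3'-methylenebis{6-[2-(4-hydroxy-2-methoxy-6-methylphenyl)-2-oxoethyl]-4-methoxy-2H-pyran-2-one}, via dilithium bis-dienolate 11 (not isolated), via bis-silyl diketone 12 (not isolated)
Conditions: LiN(SiMe3)2 (4.6 equiv), THF, −78 °C, 1 h; 10 in THF, −78 → −20 °C; AcOH (6 equiv), then Bu4NF (2.5 equiv), 0 °C → rt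
Reagents that add atoms: none
Why: Vinylogous Claisen-type C-acylation in which the 6-methyl groups are the only acidic positions of 5 (C3 is substituted, the anion is delocalised over C5, C3 and the lactone carbonyl), the primary carbanions take the hindered aroyl chloride, the second equivalent of amide per arm deprotonates the more acidic keto-pyranone as it forms so that neither proton transfer nor a second acylation interferes, and buffered fluoride then removes both aryl silyl ethers in the same flask.

Step 8
Reactants: 13 3,3'-methylenebis{6-[2-(4-hydroxy-2-methoxy-6-methylphenyl)-2-oxoethyl]-4-methoxy-2H-pyran-2-one}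
Product: 15 Digriseophene A, via ring-opened bis-ester 14 (not isolated)
Conditions: Mg(OMe)2 (10 equiv), MeOH, reflux, under Ar; then 1 M HCl, 0 °C
Reagents that add atoms: none
Why: Methoxide, delivered as its magnesium salt, adds to the lactone carbonyl of each 4-methoxy-2-pyranone and opens it to the methyl (2E)-3-methoxy-5,7-dioxohept-2-enoate 14, held as a magnesium chelate of its 5,7-diketone; the chelated C6 carbanion then attacks the ester carbonyl (Claisen, Dieckmann-type condensation), methoxide leaves and the cyclohexadienone enolises to aromatic ring A, so the step is an overall isomerisation driven by aromatisation and phenoxide formation. The closest known reaction type is the magnesium methoxide conversion of 6-(2-oxoalkyl)-4-oxygenated 2-pyranones into acylphloroglucinols, the laboratory counterpart of polyketide Claisen folding, run here twice in one molecule. Each ring A closes in a 6-exo-trig mode (enolate carbon onto ester carbonyl), which is possible because the ester and chain C4 stay cis on the enol-ether double bond inherited from the pyranone ring. No stereocentre is formed. The step needs Claisen closure to win over aldol closure, O-cyclisation and retro-Claisen cleavage: the aldol mode cannot aromatise because chain C2 carries the bridge and is locked in the enol ether, O-cyclisations (back to the pyranone or to a 4-pyranone) are reversible under methoxide, exchange of the 4-methoxy group with the solvent is degenerate, and the aryl ketone is shielded by the two ortho substituents of ring B and deactivated by its para phenoxide. The former lactone carbonyl and ring oxygen become the two hydroxyls that flank the aroyl group, and the methoxy group ends between the bridge carbon and the free CH, as in the target.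

Compound list
1 | 4-hydroxy-6-methyl-2H-pyran-2-one (triacetic acid lactone) | Cc1cc(O)cc(=O)o1 | starting material
2 | formaldehyde | C=O | starting material
3 | 6-methyl-3-methylidene-2H-pyran-2,4(3H)-dione | C=C1C(=O)C=C(C)OC1=O | intermediate
4 | 3,3'-methylenebis(4-hydroxy-6-methyl-2H-pyran-2-one) | Cc1cc(O)c(Cc2c(O)cc(C)oc2=O)c(=O)o1 | intermediate
5 | 3,3'-methylenebis(4-methoxy-6-methyl-2H-pyran-2-one) | COc1cc(C)oc(=O)c1Cc1c(OC)cc(C)oc1=O | intermediate
6 | 2,4-dihydroxy-6-methylbenzaldehyde | Cc1cc(O)cc(O)c1C=O | starting material
7 | 2-hydroxy-6-methyl-4-[(triisopropylsilyl)oxy]benzaldehyde | Cc1cc(O[Si](C(C)C)(C(C)C)C(C)C)cc(O)c1C=O | intermediate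
8 | 2-methoxy-6-methyl-4-[(triisopropylsilyl)oxy]benzaldehyde | COc1cc(O[Si](C(C)C)(C(C)C)C(C)C)cc(C)c1C=O | intermediate
9 | 2-methoxy-6-methyl-4-[(triisopropylsilyl)oxy]benzoic acid | COc1cc(O[Si](C(C)C)(C(C)C)C(C)C)cc(C)c1C(=O)O | intermediate
10 | 2-methoxy-6-methyl-4-[(triisopropylsilyl)oxy]benzoyl chloride | COc1cc(O[Si](C(C)C)(C(C)C)C(C)C)cc(C)c1C(=O)Cl | intermediate
11 | dilithium bis-dienolate of 5 (both 6-methyl groups deprotonated; drawn C-lithiated) | [Li]Cc1cc(OC)c(Cc2c(OC)cc(C[Li])oc2=O)c(=O)o1 | intermediate
12 | 3,3'-methylenebis(4-methoxy-6-{2-[2-methoxy-6-methyl-4-(triisopropylsilyloxy)phenyl]-2-oxoethyl}-2H-pyran-2-one) | COc1cc(CC(=O)c2c(C)cc(O[Si](C(C)C)(C(C)C)C(C)C)cc2OC)oc(=O)c1Cc1c(OC)cc(CC(=O)c2c(C)cc(O[Si](C(C)C)(C(C)C)C(C)C)cc2OC)oc1=O | intermediate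
13 | 3,3'-methylenebis{6-[2-(4-hydroxy-2-methoxy-6-methylphenyl)-2-oxoethyl]-4-methoxy-2H-pyran-2-one} | COc1cc(CC(=O)c2c(C)cc(O)cc2OC)oc(=O)c1Cc1c(OC)cc(CC(=O)c2c(C)cc(O)cc2OC)oc1=O | intermediate
14 | dimethyl 2,2'-methylenebis[(2E)-7-(4-hydroxy-2-methoxy-6-methylphenyl)-3-methoxy-5,7-dioxohept-2-enoate] (present as its magnesium enolate) | COC(=O)/C(C/C(C(=O)OC)=C(\OC)CC(=O)CC(=O)c1c(C)cc(O)cc1OC)=C(\CC(=O)CC(=O)c1c(C)cc(O)cc1OC)OC | intermediate
15 | Digriseophene A, bis[2,4-dihydroxy-3-(4-hydroxy-2-methoxy-6-methylbenzoyl)-6-methoxyphenyl]methane (achiral) | COc1cc(O)c(C(=O)c2c(C)cc(O)cc2OC)c(O)c1Cc1c(OC)cc(O)c(C(=O)c2c(C)cc(O)cc2OC)c1O | target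

Total step count: 8. Longest linear sequence: 6 (steps 3, 4, 5, 6, 7, 8); the pyranone branch (steps 1, 2) joins at step 7.

Steps most likely to fail

Step 8. The twofold ring transformation may stop after one ring or the halves may interfere: methanolysis of the enolised pyranone rings may be incomplete, a phenoxide of the first-formed ring A may capture the second pyranone, or the methylene bridge between two phloroglucinol rings may be lost by base-induced fragmentation on prolonged heating. Ring A would then be closed on a monomer and the bridge made last. The fallback sets out from acid chloride 10. Commercial 4-methoxy-6-methyl-2H-pyran-2-one F1 would be lithiated at its methyl group with LiN(SiMe3)2 and acylated with 10 to give 4-methoxy-6-{2-[2-methoxy-6-methyl-4-(triisopropylsilyloxy)phenyl]-2-oxoethyl}-2H-pyran-2-one F2. Bu4NF/AcOH would convert F2 into 6-[2-(4-hydroxy-2-methoxy-6-methylphenyl)-2-oxoethyl]-4-methoxy-2H-pyran-2-one F3. Mg(OMe)2 in methanol would convert F3 by the single ring transformation into (2,6-dihydroxy-4-methoxyphenyl)(4-hydroxy-2-methoxy-6-methylphenyl)methanone F4. Two molecules of F4, used in excess and recovered, would be joined with formaldehyde 2 at the free carbons of ring A; the fallback comes back to the route at compound 15.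

Step 7. C-acylation may be slow at the doubly ortho-substituted aroyl chloride, O-acylation or consumption of the chloride by the amide base may compete, or the reaction may stall after one arm. The ketones would then be made by aldol addition and oxidation. The fallback sets out from 5 (as its dianion 11) and aldehyde 8. Addition at −78 °C would give 3,3'-methylenebis(6-{2-hydroxy-2-[2-methoxy-6-methyl-4-(triisopropylsilyloxy)phenyl]ethyl}-4-methoxy-2H-pyran-2-one) F5, a mixture of diastereomers whose carbinol centres are removed next. Dess–Martin periodinane would oxidise F5 to 12, and Bu4NF/AcOH would give 13, where the fallback comes back to the route.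

Step 2. Methylation may go to carbon C3 or to the lactone oxygen, or stop at the mono-ether because of the hydrogen bonds between the two rings. The order of methylation and bridging would then be reversed. The fallback sets out from formaldehyde 2 (as paraformaldehyde). Commercial 4-methoxy-6-methyl-2H-pyran-2-one F6, the same substance as F1, would be condensed with it 2:1 in AcOH with H2SO4; two molecules of F6 are taken up per formaldehyde. This is a Friedel–Crafts-type hydroxyalkylation and alkylation at C3, the carbon at which this enol ether is attacked by electrophiles such as bromine, and it is argued from mechanism rather than from a close precedent. The fallback comes back to the route at compound 5.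

Further compounds
F1 | step 8 | 4-methoxy-6-methyl-2H-pyran-2-one | COc1cc(C)oc(=O)c1
F2 | step 8 | 4-methoxy-6-{2-[2-methoxy-6-methyl-4-(triisopropylsilyloxy)phenyl]-2-oxoethyl}-2H-pyran-2-one | COc1cc(CC(=O)c2c(C)cc(O[Si](C(C)C)(C(C)C)C(C)C)cc2OC)oc(=O)c1
F3 | step 8 | 6-[2-(4-hydroxy-2-methoxy-6-methylphenyl)-2-oxoethyl]-4-methoxy-2H-pyran-2-one | COc1cc(CC(=O)c2c(C)cc(O)cc2OC)oc(=O)c1
F4 | step 8 | (2,6-dihydroxy-4-methoxyphenyl)(4-hydroxy-2-methoxy-6-methylphenyl)methanone | COc1cc(O)c(C(=O)c2c(C)cc(O)cc2OC)c(O)c1
F5 | step 7 | 3,3'-methylenebis(6-{2-hydroxy-2-[2-methoxy-6-methyl-4-(triisopropylsilyloxy)phenyl]ethyl}-4-methoxy-2H-pyran-2-one), mixture of diastereomers | COc1cc(CC(O)c2c(C)cc(O[Si](C(C)C)(C(C)C)C(C)C)cc2OC)oc(=O)c1Cc1c(OC)cc(CC(O)c2c(C)cc(O[Si](C(C)C)(C(C)C)C(C)C)cc2OC)oc1=O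
F6 | step 2 | 4-methoxy-6-methyl-2H-pyran-2-one | COc1cc(C)oc(=O)c1
A1 | direct plan | 1-methoxy-3,5-bis(methoxymethoxy)benzene | COCOc1cc(OC)cc(OCOC)c1
A2 | direct plan | 4-(benzyloxy)-2-methoxy-6-methylbenzaldehyde | COc1cc(OCc2ccccc2)cc(C)c1C=O
A3 | direct plan | [4-(benzyloxy)-2-methoxy-6-methylphenyl](2,6-dihydroxy-4-methoxyphenyl)methanone | COc1cc(O)c(C(=O)c2c(C)cc(OCc3ccccc3)cc2OC)c(O)c1
A4 | direct plan | [4-(benzyloxy)-2-methoxy-6-methylphenyl]{3-[(dimethylamino)methyl]-2,6-dihydroxy-4-methoxyphenyl}methanone | COc1cc(O)c(C(=O)c2c(C)cc(OCc3ccccc3)cc2OC)c(O)c1CN(C)C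
A5 | direct plan | bis{3-[4-(benzyloxy)-2-methoxy-6-methylbenzoyl]-2,4-dihydroxy-6-methoxyphenyl}methane | COc1cc(O)c(C(=O)c2c(C)cc(OCc3ccccc3)cc2OC)c(O)c1Cc1c(OC)cc(O)c(C(=O)c2c(C)cc(OCc3ccccc3)cc2OC)c1O
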